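Locants: unprimed = upper chroman (benzo ring A, aryl ring B on C3); primed = lower chroman (benzo ring D); double-primed = central arene (ring C: C1'' bonded to C4, C2'' methoxy, C4'' hydroxyl, C6'' bonded to C3').

## The problem

Target 31 is an isoflavan dimer built around one crowded carbon: C4 of the upper chroman carries ring C and sits next to C3, which carries the 2,3-dihydroxy-4-methoxyphenyl ring B, and ring C carries, ortho to this junction, C3' of a second 7-hydroxychroman. Ring C is a 1,2,3,5-tetrasubstituted resorcinol monomethyl ether; substitution or metalation of a preformed resorcinol would favour the carbon between the two oxygens or the open C5'', not C1''. Three stereocentres must be set: C3 (R) and C4 (S), trans across the upper pyran ring, and C3' (R) on the lower one. C3 and C4 are neighbours, so either can direct the other, and with a carbonyl at C2 the C3 centre can be equilibrated to trans; C3' is insulated from them by ring C and needs its own source of asymmetry, although its presence makes wrong C3/C4 isomers separable diastereomers. C4 is doubly benzylic between electron-rich arenes and bonded to a 2,6-disubstituted aryl group, so bond formation there is hindered and the finished centre is easily ionised by acid; the pyrogallol-type ring B and the other phenols are oxidation-prone and should stay masked to the end. Intermediates in which C3' stands next to a formyl or alkynyl ketone group are base-labile, because deprotonation there can expel the ring aryloxide. The enabling feature is that C1'' and C6'', the two carbon-substituted atoms of ring C, are adjacent and can be the two carbons of an alkyne, while C2''–C5'', oxygenated at C2'' and C4'', is a 1,3-dioxygenated diene unit; with C4 as a ketone carbon the alkyne is polarised so that only one orientation of the two pieces is expected.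

## Retrosynthesis

31 from 30. The five phenolic O–H bonds are traced back to O–benzyl bonds. One neutral hydrogenolysis then releases all phenols in the last step; the two methyl ethers and both pyran rings are inert to it. Penta-ether 30 is no simpler in skeleton but is robust towards base, hydride and air. The forward step must only avoid oxidation of the liberated pyrogallol-type ring.

30 from 29 and 28. The O1–C2 ether bond is cut to give phenol–primary alcohol 29, and C2 is then raised to the lactone carbonyl of 28. Cutting C4–C4a instead would require a free cation at C4 (see Alternative 3). The carbonyl at C2 makes C3 an enolisable carbon, so the C3–C4 bond can be made by enolate chemistry and the trans arrangement can be secured by equilibration. The forward steps are a hydride reduction and a ring closure at a primary carbon, neither touching a stereocentre.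

28 from 21 and 25. The C3–C4 bond and the O1–C2 acyl bond are cut, leading to ortho-quinone methide 27 (released from sulfonyl phenol 21) and arylacetic acid 25 (activated as anhydride 26). Cutting C4–C1'' instead would need a 2,6-disubstituted aryl nucleophile with the same regiochemical problem as ring C itself. The cut removes ring B, one ring and both upper stereocentres at once. The forward reaction must form a bond to a methide carbon flanked by a 2,6-disubstituted aryl group, with catalyst control of both new centres.

21 from 19, 18 and 17. These are functional-group changes only: the sulfonyl-bearing carbon of 21 is the carbinol carbon of 19, the ketone carbon of 18 and of phenol 17. Keeping C4 at the ketone level back to this point is what the ring C synthesis needs. The forward steps ask for reduction of a hindered diaryl ketone and for exchange of hydroxyl against sulfinate with release of the ortho phenol.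

17 from 13 and 14. The ring C bonds C1''–C2'' and C5''–C6'' are cut, giving ynone 13 and diene 14. This cut is preferred to any substitution on a preformed resorcinol because the positions of aroyl, methoxy, hydroxyl and chromanyl follow from the polarity of the two partners, and methoxy and hydroxyl emerge differentiated. The precursor 13 is an acyclic alkyne with one stereocentre and 14 is a commodity diene. The forward reaction must be regioselective and must leave the propargylic C3' centre untouched.

13 from 12, 9 and 10. The ynone is traced to propargylic alcohol 12 and this to the bond between the carbinol carbon and the alkyne, giving acetylide 11 (from dibromo-olefin 9) and aldehyde 10. Cutting the C3'–alkyne bond instead would need a stereospecific coupling at a secondary carbon. Both fragments are small, and ring A arrives complete with its oxygen pattern.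

9 from 8, 7, 6 and 5. The alkyne carbon bonded to C3' is the former carboxyl carbon of acid 6; aldehyde 8 and alcohol 7 lie between. C3' is traced to the C3=C4 double bond of chromene acid 5, because a β-aryl-α-substituted acrylic acid is a favourable substrate class for asymmetric hydrogenation. The forward sequence must keep base away from aldehyde 8.

5 from 4, 2 and 3; 10 from 2; 2 from 1. The lower pyran ring is cut at O1'–C2' and C3'–C4', giving salicylaldehyde 2 and acrylate 3 through ester 4. The same aldehyde 2, from 1 by selective benzylation, also supplies ring A as its methoxymethyl ether 10, so one starting material feeds both benzo rings.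

25 from 24, 23 and 22. The arylacetic acid is cut at the CH2–CO2H bond via nitrile 24 to bis-benzyl aldehyde 23 and commercial aldehyde 22, which already carries the oxygen pattern of ring B.

## Roads not taken

Alternative 1: Ring C is kept and both carbon arms are attached in one step, cutting the C1''–carbonyl bond and the C6''–CH2 bond. In the forward sense, fluoride releases a 3-methoxy-5-benzyloxy aryne from silylaryl triflate A2. The enolate carbon of β-ketoester A3 adds to the aryne carbon remote from methoxy, the aryl anion closes onto the ketone, and the four-membered alkoxide fragments to the ortho-acyl arylacetate A1.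
- Merits: a convergent union at ambient temperature, orientation steered by the methoxy group, and no stereocentre exposed during the ring C event.
- Weak points: A1 contains neither ring of the lower chroman nor C3' as a stereocentre. The lower chroman would have to be grown afterwards from the arylacetate by enantioselective benzylation, reduction and ether closure, all beside a hindered diaryl ketone. A2 is itself a 1,2,3,5-tetrasubstituted arene whose synthesis meets the regiochemical problem the plan is meant to avoid.
- Comparison: this road is milder and at least as convergent in its key step. The chosen plan sets against it that C3' enters already configured by a catalytic hydrogenation, that the oxygen pattern of ring C is created rather than engineered, and that nothing remains to be built on ring C after the key step.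

Alternative 2: The upper pyran ring is cut at C3–C4 and at the O1–C2 acyl bond. In the forward sense, base frees an ortho-quinone methide from sulfonyl phenol A5 (the same compound as 21), an isothiourea-bound enolate from active ester A6 adds to it, and lactonisation gives trans-dihydrocoumarin A4 (the same compound as 28).
- Merits: the most productive single step available for this target: two bonds, one ring and both upper stereocentres under catalyst control.
- Weak points: as the organising idea it leaves open how ring C in A5 is assembled, and the methide carbon is flanked by a 2,6-disubstituted aryl group.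
- Comparison: the chosen plan adopts this reaction as its end game (step 18), so the two are complementary. If A5 were made by substitution chemistry on a preformed isoflavan, the route would be shorter, but it would depend on functionalising C1'' in preference to C3'' and C5''. The chosen plan sets certainty of the ring C pattern against that saving.

Alternative 3: The upper pyran ring is closed last by cutting C4–C4a. In the forward sense, a Lewis acid ionises benzylic alcohol A8, and the tethered 3-benzyloxyphenyl ether attacks the cation para to its benzyloxy group to give penta-benzyl ether A7 (the same compound as 30), trans to the C3 aryl group.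
- Merits: the closure arrives directly at the chroman oxidation level, so the lactone reduction and the etherification of the chosen plan are not needed, and C3 steers C4 without a chiral catalyst.
- Weak points: the C4 cation has other outlets. The ortho-benzyloxy oxygen of ring B can close a five-membered ring with loss of benzyl, the electron-rich ring B can migrate through a phenonium ion, and elimination to a stilbene is possible. A8 still needs ring C with its full pattern and a separately set C3.
- Comparison: this road is two steps shorter at the end. The chosen plan sets against it that C3 and C4 are formed together under catalyst control, with the trans relation backed by equilibration, and that no free cation is generated next to participating groups.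

Key step: step 11

Assumptions: diene 14 is bought and distilled before use. The ligand and catalyst antipodes named in steps 4 and 18 are assigned by analogy with the usual sense of induction of these catalyst classes; the mirror-image ligand or catalyst is used if the first run shows the opposite sense.

## Route

Step 1
Reactants: 1 2,4-dihydroxybenzaldehyde
Product: 2 4-(benzyloxy)-2-hydroxybenzaldehyde
Conditions: BnBr (1.05 equiv), NaHCO3, MeCN, reflux
Reagents that add atoms: benzyl bromide, BrCc1ccccc1
Why: Williamson etherification; the 2-hydroxyl is held in a hydrogen bond to the formyl group and is the weaker nucleophile under a mild base, so alkylation should go to the 4-hydroxyl.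

Step 2
Reactants: 2 4-(benzyloxy)-2-hydroxybenzaldehyde, 3 tert-butyl acrylate
Product: 4 tert-butyl 7-(benzyloxy)-2H-chromene-3-carboxylate
Conditions: 3 (3 equiv), 1,4-diazabicyclo[2.2.2]octane (DABCO, 0.5 equiv), CHCl3–H2O, rt to 40 °C
Reagents that add atoms: none
Why: Baylis–Hillman reaction of the salicylaldehyde, then oxa-Michael closure by the phenol oxygen and loss of water, the known route from salicylaldehydes and acrylates to 2H-chromene-3-carboxylates; the bulky tert-butyl ester suppresses lactonisation to a coumarin.

Step 3
Reactants: 4 tert-butyl 7-(benzyloxy)-2H-chromene-3-carboxylate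
Product: 5 7-(benzyloxy)-2H-chromene-3-carboxylic acid
Conditions: CF3CO2H, CH2Cl2, 0 °C to rt
Reagents that add atoms: none
Why: Acidolysis of the tert-butyl ester with loss of isobutene; aryl benzyl ethers are stable to trifluoroacetic acid at this temperature.

Step 4
Reactants: 5 7-(benzyloxy)-2H-chromene-3-carboxylic acid
Product: 6 (S)-7-(benzyloxy)chroman-3-carboxylic acid
Conditions: H2 (10 bar), Ru(OAc)2[(R)-BINAP] (1 mol%), MeOH, 30 °C
Reagents that add atoms: none
Why: Carboxylate-directed asymmetric hydrogenation of a β-aryl-α-substituted acrylic acid, a substrate class that includes 2H-chromene-3-carboxylic acids; the catalyst delivers both hydrogens to one face of C3=C4 and so sets the future C3', and the homogeneous catalyst leaves the benzyl ether intact.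

Step 5
Reactants: 6 (S)-7-(benzyloxy)chroman-3-carboxylic acid
Product: 7 (R)-[7-(benzyloxy)chroman-3-yl]methanol
Conditions: BH3·THF, THF, 0 °C to rt; MeOH quench
Reagents that add atoms: none
Why: Chemoselective borane reduction of a carboxylic acid through the acyloxyborane; the medium is non-basic, so the centre α to the carboxyl and β to the ring oxygen is not at risk (the descriptor changes only because the priorities change).

Step 6
Reactants: 7 (R)-[7-(benzyloxy)chroman-3-yl]methanol
Product: 8 (S)-7-(benzyloxy)chroman-3-carbaldehyde
Conditions: Dess–Martin periodinane, CH2Cl2, 0 °C to rt; used crude at once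
Reagents that add atoms: none
Why: Hypervalent-iodine oxidation under neutral conditions; no base is present, which matters because enolisation of this aldehyde would allow β-elimination of the ring aryloxide and racemisation.

Step 7
Reactants: 8 (S)-7-(benzyloxy)chroman-3-carbaldehyde
Product: 9 (R)-7-(benzyloxy)-3-(2,2-dibromovinyl)chroman
Conditions: CBr4, PPh3, CH2Cl2, 0 °C
Reagents that add atoms: carbon tetrabromide, BrC(Br)(Br)Br
Why: Corey–Fuchs dibromo-olefination, a Wittig reaction of the weakly basic ylide Ph3P=CBr2; it is preferred to the alkoxide-mediated diazophosphonate homologation so that the α-stereocentre never meets a base.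

Step 8
Reactants: 2 4-(benzyloxy)-2-hydroxybenzaldehyde
Product: 10 4-(benzyloxy)-2-(methoxymethoxy)benzaldehyde
Conditions: MeOCH2Cl, iPr2NEt, CH2Cl2, 0 °C to rt
Reagents that add atoms: chloromethyl methyl ether, COCCl
Why: O-alkylation of the phenol by the oxocarbenium ion of the α-chloro ether; the acetal masks the oxygen that becomes O1, survives organolithium, oxidant and heat, and is removable beside benzyl ethers.

Step 9
Reactants: 9 (R)-7-(benzyloxy)-3-(2,2-dibromovinyl)chroman, 10 4-(benzyloxy)-2-(methoxymethoxy)benzaldehyde
Product: 12 1-[4-(benzyloxy)-2-(methoxymethoxy)phenyl]-3-[(R)-7-(benzyloxy)chroman-3-yl]prop-2-yn-1-ol (both carbinol epimers), via lithium acetylide 11 (not isolated)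
Conditions: n-BuLi (2.1 equiv), THF, −78 to −20 °C; then 10, −78 to 0 °C; sat. aq. NH4Cl
Reagents that add atoms: none
Why: Second stage of the Corey–Fuchs sequence: bromine–lithium exchange, α-elimination with 1,2-hydrogen shift and deprotonation give acetylide 11, which undergoes 1,2-addition to aldehyde 10. The propargylic C–H is far less acidic than the alkyne C–H, so C3' is untouched, and the carbinol configuration is irrelevant because it is oxidised next.

Step 10
Reactants: 12 1-[4-(benzyloxy)-2-(methoxymethoxy)phenyl]-3-[(R)-7-(benzyloxy)chroman-3-yl]prop-2-yn-1-ol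
Product: 13 1-[4-(benzyloxy)-2-(methoxymethoxy)phenyl]-3-[(R)-7-(benzyloxy)chroman-3-yl]prop-2-yn-1-one
Conditions: MnO2 (excess), CH2Cl2, rt
Reagents that add atoms: none
Why: Heterogeneous oxidation of a doubly activated (benzylic and propargylic) alcohol on manganese dioxide; the neutral medium avoids isomerisation of the ynone to an allenyl ketone.

Step 11
Reactants: 13 1-[4-(benzyloxy)-2-(methoxymethoxy)phenyl]-3-[(R)-7-(benzyloxy)chroman-3-yl]prop-2-yn-1-one, 14 1,1-dimethoxy-3-(trimethylsilyloxy)buta-1,3-diene
Product: 17 [4-(benzyloxy)-2-(methoxymethoxy)phenyl]{2-[(R)-7-(benzyloxy)chroman-3-yl]-4-hydroxy-6-methoxyphenyl}methanone, via cyclohexadiene cycloadduct 15 (not isolated), via aryl trimethylsilyl ether 16 (not isolated)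
Conditions: 14 (3 equiv), toluene, 110 °C, sealed tube, Ar; then 1 M aq. HCl–THF, 0 °C, brief
Reagents that add atoms: none
Why: This is a thermal [4+2] cycloaddition of a 1,1-dialkoxy-3-silyloxydiene with an ynone followed by aromatisation, a benzannulation established for ynones and ynoates. The terminal CH2 of 14, onto which both the silyloxy and the ketene-acetal oxygens push electron density, bonds to the β-alkynyl carbon of 13 (the one bearing the chromanyl group), and the acetal carbon bonds to the α-carbon, in a concerted but strongly asynchronous, Mukaiyama–Michael-like transition state. Ring C is thus closed by intermolecular cycloaddition, both new bonds (C5''–C6'' and C1''–C2'') arising together to give the 1,4-cyclohexadiene 15. Adduct 15 loses methanol across the ring (methoxy from C2'', hydrogen from C5''), driven by aromatisation, to give silyl ether 16, which dilute acid cleaves to phenol 17 without touching the methoxymethyl acetal. No stereocentre is formed. The selectivity required is regiochemical and is secured by the matched polarisation of the ketone-polarised alkyne and the donor-polarised diene, which places the aroyl group beside the surviving methoxy, the hydroxyl para to it and the chromanyl group beside an unsubstituted carbon. The second requirement, retention at C3', is met because no base is present to remove the propargylic hydrogen, whose loss would open the way to an allenyl ketone and to expulsion of the ring oxygen. Methoxy and hydroxyl emerge differentiated, so no selective alkylation is needed later.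

Step 12
Reactants: 17 [4-(benzyloxy)-2-(methoxymethoxy)phenyl]{2-[(R)-7-(benzyloxy)chroman-3-yl]-4-hydroxy-6-methoxyphenyl}methanone
Product: 18 [4-(benzyloxy)-2-(methoxymethoxy)phenyl]{4-(benzyloxy)-2-[(R)-7-(benzyloxy)chroman-3-yl]-6-methoxyphenyl}methanone
Conditions: BnBr, K2CO3, DMF, rt
Reagents that add atoms: benzyl bromide, BrCc1ccccc1
Why: Williamson etherification of an acidic para-acyl phenol; masking this hydroxyl is necessary because a free para-hydroxyl would divert step 18 through a para-quinone methide.

Step 13
Reactants: 18 [4-(benzyloxy)-2-(methoxymethoxy)phenyl]{4-(benzyloxy)-2-[(R)-7-(benzyloxy)chroman-3-yl]-6-methoxyphenyl}methanone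
Product: 19 [4-(benzyloxy)-2-(methoxymethoxy)phenyl]{4-(benzyloxy)-2-[(R)-7-(benzyloxy)chroman-3-yl]-6-methoxyphenyl}methanol (both carbinol epimers)
Conditions: LiAlH4, THF, 0 °C to rt
Reagents that add atoms: none
Why: Hydride addition to a diaryl ketone flanked by three ortho substituents, for which LiAlH4 is chosen; the carbinol configuration is irrelevant (the carbon is planarised in step 18), and reducing while the ortho oxygen is still protected prevents over-reduction through a quinone methide.

Step 14
Reactants: 19 [4-(benzyloxy)-2-(methoxymethoxy)phenyl]{4-(benzyloxy)-2-[(R)-7-(benzyloxy)chroman-3-yl]-6-methoxyphenyl}methanol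
Product: 21 5-(benzyloxy)-2-{[4-(benzyloxy)-2-((R)-7-(benzyloxy)chroman-3-yl)-6-methoxyphenyl](4-methylbenzenesulfonyl)methyl}phenol (both epimers at the sulfonyl-bearing carbon), via methoxymethyl-protected sulfone 20 (not isolated)
Conditions: p-TolSO2Na (5 equiv), 3 M aq. HCl, MeOH–THF, rt to 40 °C
Reagents that add atoms: sodium p-toluenesulfinate, Cc1ccc(S(=O)[O-])cc1.[Na+]
Why: Acid ionises the doubly donor-stabilised benzhydrol and p-toluenesulfinic acid captures the cation at sulfur (SN1 sulfone formation, the standard entry to 2-(sulfonylalkyl)phenols); the same acid in methanol then cleaves the methoxymethyl acetal, while excess sulfinate keeps the re-ionisable centre capped.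

Step 15
Reactants: 22 2,3-dihydroxy-4-methoxybenzaldehyde
Product: 23 2,3-bis(benzyloxy)-4-methoxybenzaldehyde
Conditions: BnBr (2.4 equiv), K2CO3, DMF, 60 °C
Reagents that add atoms: benzyl bromide, BrCc1ccccc1
Why: Double Williamson etherification; heating is used because the hydroxyl ortho to the formyl group is hydrogen-bonded and reacts second.

Step 16
Reactants: 23 2,3-bis(benzyloxy)-4-methoxybenzaldehyde
Product: 24 2-[2,3-bis(benzyloxy)-4-methoxyphenyl]acetonitrile
Conditions: p-toluenesulfonylmethyl isocyanide (TosMIC), t-BuOK, DME, −40 °C; then MeOH, reflux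
Reagents that add atoms: p-toluenesulfonylmethyl isocyanide, Cc1ccc(S(=O)(=O)C[N+]#[C-])cc1
Why: Van Leusen reductive cyanation: the metalated isocyanide adds to the aldehyde, the oxazoline formed opens, and methanolysis expels sulfinate and formate to leave the one-carbon-homologated nitrile; low temperature with a strong base disfavours the competing oxazole.

Step 17
Reactants: 24 2-[2,3-bis(benzyloxy)-4-methoxyphenyl]acetonitrile
Product: 25 2-[2,3-bis(benzyloxy)-4-methoxyphenyl]acetic acid
Conditions: KOH, EtOH–H2O, reflux; then aq. HCl
Reagents that add atoms: water, O (delivered as hydroxide from potassium hydroxide, [K+].[OH-])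
Why: Base hydrolysis of the nitrile through the amide to the carboxylate; benzyl and methyl aryl ethers are inert to aqueous alkali.

Step 18
Reactants: 21 5-(benzyloxy)-2-{[4-(benzyloxy)-2-((R)-7-(benzyloxy)chroman-3-yl)-6-methoxyphenyl](4-methylbenzenesulfonyl)methyl}phenol, 25 2-[2,3-bis(benzyloxy)-4-methoxyphenyl]acetic acid
Product: 28 (3R,4S)-7-(benzyloxy)-4-{4-(benzyloxy)-2-[(R)-7-(benzyloxy)chroman-3-yl]-6-methoxyphenyl}-3-[2,3-bis(benzyloxy)-4-methoxyphenyl]chroman-2-one, via mixed pivalic anhydride 26 (not isolated), via ortho-quinone methide 27 (not isolated)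
Conditions: 25 (1.5 equiv), t-BuCOCl, iPr2NEt, CH2Cl2, 0 °C; then 21, isothiourea (2S,3R)-HyperBTM [(2S,3R)-3-isopropyl-2-phenyl-3,4-dihydro-2H-benzo[4,5]thiazolo[3,2-a]pyrimidine] (10 mol%), Cs2CO3, CH2Cl2, 0 °C to rt
Reagents that add atoms: none
Why: Isothiourea-catalysed Michael addition–lactonisation of a C(1)-ammonium enolate with an ortho-quinone methide freed from a 2-(sulfonylalkyl)phenol, a known formal [4+2] route to 3,4-dihydrocoumarins. Cs2CO3 expels sulfinate from 21 to give 27, the catalyst is acylated by 26 and deprotonated to the (Z)-enolate, this adds through its unshielded face to the methide carbon, and the phenoxide closes the lactone and frees the catalyst. C3 is set by the catalyst (the face away from its phenyl group), C4 by the anti approach of the two aryl-bearing carbons; any cis lactone should epimerise at C3 to trans under the carbonate.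

Step 19
Reactants: 28 (3R,4S)-7-(benzyloxy)-4-{4-(benzyloxy)-2-[(R)-7-(benzyloxy)chroman-3-yl]-6-methoxyphenyl}-3-[2,3-bis(benzyloxy)-4-methoxyphenyl]chroman-2-one
Product: 29 (2R,3S)-3-[4-(benzyloxy)-2-hydroxyphenyl]-3-{4-(benzyloxy)-2-[(R)-7-(benzyloxy)chroman-3-yl]-6-methoxyphenyl}-2-[2,3-bis(benzyloxy)-4-methoxyphenyl]propan-1-ol
Conditions: LiAlH4, THF, 0 °C
Reagents that add atoms: none
Why: Hydride reduction of an aryl ester (lactone) to phenol and primary alcohol; addition to the activated phenolic ester and to the transient aldehyde is faster than enolisation, so C3 should keep its configuration.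

Step 20
Reactants: 29 (2R,3S)-3-[4-(benzyloxy)-2-hydroxyphenyl]-3-{4-(benzyloxy)-2-[(R)-7-(benzyloxy)chroman-3-yl]-6-methoxyphenyl}-2-[2,3-bis(benzyloxy)-4-methoxyphenyl]propan-1-ol
Product: 30 (3R,4S)-7-(benzyloxy)-4-{4-(benzyloxy)-2-[(R)-7-(benzyloxy)chroman-3-yl]-6-methoxyphenyl}-3-[2,3-bis(benzyloxy)-4-methoxyphenyl]chroman
Conditions: PPh3, diisopropyl azodicarboxylate, THF, 0 °C to rt
Reagents that add atoms: none
Why: Intramolecular Mitsunobu etherification, the usual closure of isoflavans from 3-(2-hydroxyphenyl)propanols; the phenol displaces the activated primary alkoxyphosphonium in a 6-exo-tet closure, so no stereocentre takes part.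

Step 21
Reactants: 30 (3R,4S)-7-(benzyloxy)-4-{4-(benzyloxy)-2-[(R)-7-(benzyloxy)chroman-3-yl]-6-methoxyphenyl}-3-[2,3-bis(benzyloxy)-4-methoxyphenyl]chroman
Product: 31 (3R,4S)-3-(2,3-dihydroxy-4-methoxyphenyl)-4-{4-hydroxy-2-[(R)-7-hydroxychroman-3-yl]-6-methoxyphenyl}chroman-7-ol (CNP0227211.1)
Conditions: H2 (1 atm), Pd/C (10%), EtOAc–MeOH, rt, degassed solvents
Reagents that add atoms: none
Why: Hydrogenolysis of five aryl benzyl ethers; the pyran C–O bonds are not benzylic and the C4–aryl bonds are inert, so only the benzyl groups should be lost, and exclusion of air protects the pyrogallol-type ring.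

## Compound list

1 | 2,4-dihydroxybenzaldehyde | O=Cc1ccc(O)cc1O | starting material
2 | 4-(benzyloxy)-2-hydroxybenzaldehyde | O=Cc1ccc(OCc2ccccc2)cc1O | intermediate
3 | tert-butyl acrylate | C=CC(=O)OC(C)(C)C | starting material
4 | tert-butyl 7-(benzyloxy)-2H-chromene-3-carboxylate | CC(C)(C)OC(=O)C1=Cc2ccc(OCc3ccccc3)cc2OC1 | intermediate
5 | 7-(benzyloxy)-2H-chromene-3-carboxylic acid | OC(=O)C1=Cc2ccc(OCc3ccccc3)cc2OC1 | intermediate
6 | (S)-7-(benzyloxy)chroman-3-carboxylic acid | OC(=O)[C@@H]1COc2cc(OCc3ccccc3)ccc2C1 | intermediate
7 | (R)-[7-(benzyloxy)chroman-3-yl]methanol | OC[C@@H]1COc2cc(OCc3ccccc3)ccc2C1 | intermediate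
8 | (S)-7-(benzyloxy)chroman-3-carbaldehyde | O=C[C@@H]1COc2cc(OCc3ccccc3)ccc2C1 | intermediate
9 | (R)-7-(benzyloxy)-3-(2,2-dibromovinyl)chroman | BrC(Br)=C[C@@H]1COc2cc(OCc3ccccc3)ccc2C1 | intermediate
10 | 4-(benzyloxy)-2-(methoxymethoxy)benzaldehyde | COCOc1cc(OCc2ccccc2)ccc1C=O | intermediate
11 | {[(R)-7-(benzyloxy)chroman-3-yl]ethynyl}lithium (formed in the flask) | [Li]C#C[C@@H]1COc2cc(OCc3ccccc3)ccc2C1 | intermediate
12 | 1-[4-(benzyloxy)-2-(methoxymethoxy)phenyl]-3-[(R)-7-(benzyloxy)chroman-3-yl]prop-2-yn-1-ol (carbinol epimers) | OC(C#C[C@@H]1COc2cc(OCc3ccccc3)ccc2C1)c1ccc(OCc2ccccc2)cc1OCOC | intermediate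
13 | 1-[4-(benzyloxy)-2-(methoxymethoxy)phenyl]-3-[(R)-7-(benzyloxy)chroman-3-yl]prop-2-yn-1-one | O=C(C#C[C@@H]1COc2cc(OCc3ccccc3)ccc2C1)c1ccc(OCc2ccccc2)cc1OCOC | intermediate
14 | 1,1-dimethoxy-3-(trimethylsilyloxy)buta-1,3-diene | COC(OC)=CC(=C)O[Si](C)(C)C | starting material
15 | [4-(benzyloxy)-2-(methoxymethoxy)phenyl]{2-[(R)-7-(benzyloxy)chroman-3-yl]-6,6-dimethoxy-4-(trimethylsilyloxy)cyclohexa-1,4-dien-1-yl}methanone (formed in the flask) | COC1(OC)C=C(O[Si](C)(C)C)CC([C@@H]2COc3cc(OCc4ccccc4)ccc3C2)=C1C(=O)c1ccc(OCc2ccccc2)cc1OCOC | intermediate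
16 | [4-(benzyloxy)-2-(methoxymethoxy)phenyl]{2-[(R)-7-(benzyloxy)chroman-3-yl]-6-methoxy-4-(trimethylsilyloxy)phenyl}methanone (formed in the flask) | COc1cc(O[Si](C)(C)C)cc([C@@H]2COc3cc(OCc4ccccc4)ccc3C2)c1C(=O)c1ccc(OCc2ccccc2)cc1OCOC | intermediate
17 | [4-(benzyloxy)-2-(methoxymethoxy)phenyl]{2-[(R)-7-(benzyloxy)chroman-3-yl]-4-hydroxy-6-methoxyphenyl}methanone | COc1cc(O)cc([C@@H]2COc3cc(OCc4ccccc4)ccc3C2)c1C(=O)c1ccc(OCc2ccccc2)cc1OCOC | intermediate
18 | [4-(benzyloxy)-2-(methoxymethoxy)phenyl]{4-(benzyloxy)-2-[(R)-7-(benzyloxy)chroman-3-yl]-6-methoxyphenyl}methanone | COc1cc(OCc2ccccc2)cc([C@@H]2COc3cc(OCc4ccccc4)ccc3C2)c1C(=O)c1ccc(OCc2ccccc2)cc1OCOC | intermediate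
19 | [4-(benzyloxy)-2-(methoxymethoxy)phenyl]{4-(benzyloxy)-2-[(R)-7-(benzyloxy)chroman-3-yl]-6-methoxyphenyl}methanol (carbinol epimers) | COc1cc(OCc2ccccc2)cc([C@@H]2COc3cc(OCc4ccccc4)ccc3C2)c1C(O)c1ccc(OCc2ccccc2)cc1OCOC | intermediate
20 | (R)-7-(benzyloxy)-3-{5-(benzyloxy)-2-[[4-(benzyloxy)-2-(methoxymethoxy)phenyl](4-methylbenzenesulfonyl)methyl]-3-methoxyphenyl}chroman (formed in the flask) | COc1cc(OCc2ccccc2)cc([C@@H]2COc3cc(OCc4ccccc4)ccc3C2)c1C(c1ccc(OCc2ccccc2)cc1OCOC)S(=O)(=O)c1ccc(C)cc1 | intermediate
21 | 5-(benzyloxy)-2-{[4-(benzyloxy)-2-((R)-7-(benzyloxy)chroman-3-yl)-6-methoxyphenyl](4-methylbenzenesulfonyl)methyl}phenol (epimers at the sulfonyl carbon) | COc1cc(OCc2ccccc2)cc([C@@H]2COc3cc(OCc4ccccc4)ccc3C2)c1C(c1ccc(OCc2ccccc2)cc1O)S(=O)(=O)c1ccc(C)cc1 | intermediate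
22 | 2,3-dihydroxy-4-methoxybenzaldehyde | COc1ccc(C=O)c(O)c1O | starting material
23 | 2,3-bis(benzyloxy)-4-methoxybenzaldehyde | COc1ccc(C=O)c(OCc2ccccc2)c1OCc1ccccc1 | intermediate
24 | 2-[2,3-bis(benzyloxy)-4-methoxyphenyl]acetonitrile | N#CCc1ccc(OC)c(OCc2ccccc2)c1OCc1ccccc1 | intermediate
25 | 2-[2,3-bis(benzyloxy)-4-methoxyphenyl]acetic acid | OC(=O)Cc1ccc(OC)c(OCc2ccccc2)c1OCc1ccccc1 | intermediate
26 | 2-[2,3-bis(benzyloxy)-4-methoxyphenyl]acetic pivalic anhydride (formed in the flask) | CC(C)(C)C(=O)OC(=O)Cc1ccc(OC)c(OCc2ccccc2)c1OCc1ccccc1 | intermediate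
27 | 3-(benzyloxy)-6-{[4-(benzyloxy)-2-((R)-7-(benzyloxy)chroman-3-yl)-6-methoxyphenyl]methylidene}cyclohexa-2,4-dien-1-one (formed in the flask) | O=C1C=C(OCc2ccccc2)C=CC1=Cc1c(OC)cc(OCc2ccccc2)cc1[C@@H]1COc2cc(OCc3ccccc3)ccc2C1 | intermediate
28 | (3R,4S)-7-(benzyloxy)-4-{4-(benzyloxy)-2-[(R)-7-(benzyloxy)chroman-3-yl]-6-methoxyphenyl}-3-[2,3-bis(benzyloxy)-4-methoxyphenyl]chroman-2-one | COc1ccc([C@@H]2C(=O)Oc3cc(OCc4ccccc4)ccc3[C@H]2c2c(OC)cc(OCc3ccccc3)cc2[C@@H]2COc3cc(OCc4ccccc4)ccc3C2)c(OCc2ccccc2)c1OCc1ccccc1 | intermediate
29 | (2R,3S)-3-[4-(benzyloxy)-2-hydroxyphenyl]-3-{4-(benzyloxy)-2-[(R)-7-(benzyloxy)chroman-3-yl]-6-methoxyphenyl}-2-[2,3-bis(benzyloxy)-4-methoxyphenyl]propan-1-ol | COc1ccc([C@H](CO)[C@@H](c2ccc(OCc3ccccc3)cc2O)c2c(OC)cc(OCc3ccccc3)cc2[C@@H]2COc3cc(OCc4ccccc4)ccc3C2)c(OCc2ccccc2)c1OCc1ccccc1 | intermediate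
30 | (3R,4S)-7-(benzyloxy)-4-{4-(benzyloxy)-2-[(R)-7-(benzyloxy)chroman-3-yl]-6-methoxyphenyl}-3-[2,3-bis(benzyloxy)-4-methoxyphenyl]chroman | COc1ccc([C@@H]2COc3cc(OCc4ccccc4)ccc3[C@H]2c2c(OC)cc(OCc3ccccc3)cc2[C@@H]2COc3cc(OCc4ccccc4)ccc3C2)c(OCc2ccccc2)c1OCc1ccccc1 | intermediate
31 | (3R,4S)-3-(2,3-dihydroxy-4-methoxyphenyl)-4-{4-hydroxy-2-[(R)-7-hydroxychroman-3-yl]-6-methoxyphenyl}chroman-7-ol | COc1ccc([C@@H]2COc3cc(O)ccc3[C@H]2c2c(OC)cc(O)cc2[C@@H]2COc3cc(O)ccc3C2)c(O)c1O | target

## Step count and least certain steps

Total: 21 steps. Longest linear sequence: 17 steps (1 to 31 through steps 1–7, 9–14 and 18–21); step 8 and steps 15–17 are side branches.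

Step 11 (key step). The cycloaddition may be slow, because the ortho-substituted, donor-rich aroyl group is a weak activator and the alkyne carries a branched substituent, so that thermal decomposition of the diene outruns it. Prolonged heating could also allow prototropic isomerisation towards the allenyl ketone, with loss of configuration at C3' or opening of the lower pyran ring by β-elimination. The fallback changes the dienophile and adds ring A afterwards. It sets out from dibromo-olefin 9: n-BuLi followed by DMF gives the smaller and more electrophilic 3-[(R)-7-(benzyloxy)chroman-3-yl]prop-2-ynal F1. Cycloaddition of F1 with 14 and aromatisation, as in step 11, give 2-[(R)-7-(benzyloxy)chroman-3-yl]-4-hydroxy-6-methoxybenzaldehyde F2, and benzylation gives 4-(benzyloxy)-2-[(R)-7-(benzyloxy)chroman-3-yl]-6-methoxybenzaldehyde F3. The aryllithium for ring A is made by bromine–lithium exchange from 4-(benzyloxy)-1-bromo-2-(methoxymethoxy)benzene F5, itself obtained from 4-bromoresorcinol by benzylation of the hydroxyl para to bromine, giving 5-(benzyloxy)-2-bromophenol F4, and methoxymethylation. Addition of this aryllithium to F3 rejoins the route at benzhydrol 19.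

Step 18. The methide carbon of 27 is shielded on both faces by the ortho substituents of the twisted ring C, so addition of the bulky catalyst-bound enolate may be slow and oligomerisation of the quinone methide may take over. The resident C3' centre may also be mismatched with the catalyst, giving poor facial selectivity. The fallback gives up catalyst control and uses a small stoichiometric enolate. It sets out from 21 and 25: acid 25 is converted into methyl 2-[2,3-bis(benzyloxy)-4-methoxyphenyl]acetate F6 (MeI, K2CO3). Its lithium enolate (LiN(SiMe3)2, THF, −78 °C, with a second equivalent of base to release 27 from 21) adds to the methide carbon to give the open-chain phenol ester methyl 3-[4-(benzyloxy)-2-hydroxyphenyl]-3-{4-(benzyloxy)-2-[(R)-7-(benzyloxy)chroman-3-yl]-6-methoxyphenyl}-2-[2,3-bis(benzyloxy)-4-methoxyphenyl]propanoate F7. Acid-catalysed lactonisation and equilibration at C3 with an amidine base should give the two trans lactones, 28 and its (3S,4R)-diastereomer F8. These differ in their relation to C3' and are separated by chromatography; the route is rejoined at 28, at the cost of about half the material.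

Step 14. The benzhydryl cation, or the quinone methide formed once the phenol is free, may alkylate the electron-rich rings of a second molecule before sulfinate captures it, and acetal cleavage may be incomplete under conditions mild enough to avoid this. The fallback moves the acid step to a stage with no ionisable centre. It sets out from ketone 18: HCl in methanol removes the methoxymethyl group to give the chelated [4-(benzyloxy)-2-hydroxyphenyl]{4-(benzyloxy)-2-[(R)-7-(benzyloxy)chroman-3-yl]-6-methoxyphenyl}methanone F9. LiAlH4 at low temperature reduces F9 to 5-(benzyloxy)-2-{[4-(benzyloxy)-2-((R)-7-(benzyloxy)chroman-3-yl)-6-methoxyphenyl](hydroxy)methyl}phenol F10, and p-toluenesulfinic acid alone in CH2Cl2, without mineral acid, converts F10 into 21, where the route is rejoined.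

Step 4. The enantioselectivity may be insufficient, or the electron-rich, trisubstituted alkene may be reduced slowly. The fallback is a classical resolution. It sets out from 5: hydrogenation over the achiral complex [Ir(cod)(PCy3)(py)]PF6 in CH2Cl2 (benzyl ether untouched) gives racemic 7-(benzyloxy)chroman-3-carboxylic acid F11. Fractional crystallisation of its salt with 1-phenylethylamine (whichever enantiomer gives the less soluble salt of the S acid) gives 1-phenylethylammonium (S)-7-(benzyloxy)chroman-3-carboxylate F12, and acidification returns acid 6, where the route is rejoined.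

## Further compounds

F1 | step 11 | 3-[(R)-7-(benzyloxy)chroman-3-yl]prop-2-ynal | O=CC#C[C@@H]1COc2cc(OCc3ccccc3)ccc2C1
F2 | step 11 | 2-[(R)-7-(benzyloxy)chroman-3-yl]-4-hydroxy-6-methoxybenzaldehyde | COc1cc(O)cc([C@@H]2COc3cc(OCc4ccccc4)ccc3C2)c1C=O
F3 | step 11 | 4-(benzyloxy)-2-[(R)-7-(benzyloxy)chroman-3-yl]-6-methoxybenzaldehyde | COc1cc(OCc2ccccc2)cc([C@@H]2COc3cc(OCc4ccccc4)ccc3C2)c1C=O
F4 | step 11 | 5-(benzyloxy)-2-bromophenol | Oc1cc(OCc2ccccc2)ccc1Br
F5 | step 11 | 4-(benzyloxy)-1-bromo-2-(methoxymethoxy)benzene | COCOc1cc(OCc2ccccc2)ccc1Br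
F6 | step 18 | methyl 2-[2,3-bis(benzyloxy)-4-methoxyphenyl]acetate | COC(=O)Cc1ccc(OC)c(OCc2ccccc2)c1OCc1ccccc1
F7 | step 18 | methyl 3-[4-(benzyloxy)-2-hydroxyphenyl]-3-{4-(benzyloxy)-2-[(R)-7-(benzyloxy)chroman-3-yl]-6-methoxyphenyl}-2-[2,3-bis(benzyloxy)-4-methoxyphenyl]propanoate (diastereomers at C2 and C3) | COC(=O)C(c1ccc(OC)c(OCc2ccccc2)c1OCc1ccccc1)C(c1ccc(OCc2ccccc2)cc1O)c1c(OC)cc(OCc2ccccc2)cc1[C@@H]1COc2cc(OCc3ccccc3)ccc2C1
F8 | step 18 | (3S,4R)-7-(benzyloxy)-4-{4-(benzyloxy)-2-[(R)-7-(benzyloxy)chroman-3-yl]-6-methoxyphenyl}-3-[2,3-bis(benzyloxy)-4-methoxyphenyl]chroman-2-one | COc1ccc([C@H]2C(=O)Oc3cc(OCc4ccccc4)ccc3[C@@H]2c2c(OC)cc(OCc3ccccc3)cc2[C@@H]2COc3cc(OCc4ccccc4)ccc3C2)c(OCc2ccccc2)c1OCc1ccccc1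
F9 | step 14 | [4-(benzyloxy)-2-hydroxyphenyl]{4-(benzyloxy)-2-[(R)-7-(benzyloxy)chroman-3-yl]-6-methoxyphenyl}methanone | COc1cc(OCc2ccccc2)cc([C@@H]2COc3cc(OCc4ccccc4)ccc3C2)c1C(=O)c1ccc(OCc2ccccc2)cc1O
F10 | step 14 | 5-(benzyloxy)-2-{[4-(benzyloxy)-2-((R)-7-(benzyloxy)chroman-3-yl)-6-methoxyphenyl](hydroxy)methyl}phenol (carbinol epimers) | COc1cc(OCc2ccccc2)cc([C@@H]2COc3cc(OCc4ccccc4)ccc3C2)c1C(O)c1ccc(OCc2ccccc2)cc1O
F11 | step 4 | racemic 7-(benzyloxy)chroman-3-carboxylic acid | OC(=O)C1COc2cc(OCc3ccccc3)ccc2C1
F12 | step 4 | 1-phenylethylammonium (S)-7-(benzyloxy)chroman-3-carboxylate (the amine, a single enantiomer, is drawn without its configuration) | CC([NH3+])c1ccccc1.[O-]C(=O)[C@@H]1COc2cc(OCc3ccccc3)ccc2C1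
A1 | alternative 1 | ethyl 2-{5-(benzyloxy)-2-[4-(benzyloxy)-2-(methoxymethoxy)benzoyl]-3-methoxyphenyl}acetate | CCOC(=O)Cc1cc(OCc2ccccc2)cc(OC)c1C(=O)c1ccc(OCc2ccccc2)cc1OCOC
A2 | alternative 1 | 5-(benzyloxy)-3-methoxy-2-(trimethylsilyl)phenyl trifluoromethanesulfonate | COc1cc(OCc2ccccc2)cc(OS(=O)(=O)C(F)(F)F)c1[Si](C)(C)C
A3 | alternative 1 | ethyl 3-[4-(benzyloxy)-2-(methoxymethoxy)phenyl]-3-oxopropanoate | CCOC(=O)CC(=O)c1ccc(OCc2ccccc2)cc1OCOC
A4 | alternative 2 | (3R,4S)-7-(benzyloxy)-4-{4-(benzyloxy)-2-[(R)-7-(benzyloxy)chroman-3-yl]-6-methoxyphenyl}-3-[2,3-bis(benzyloxy)-4-methoxyphenyl]chroman-2-one | COc1ccc([C@@H]2C(=O)Oc3cc(OCc4ccccc4)ccc3[C@H]2c2c(OC)cc(OCc3ccccc3)cc2[C@@H]2COc3cc(OCc4ccccc4)ccc3C2)c(OCc2ccccc2)c1OCc1ccccc1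
A5 | alternative 2 | 5-(benzyloxy)-2-{[4-(benzyloxy)-2-((R)-7-(benzyloxy)chroman-3-yl)-6-methoxyphenyl](4-methylbenzenesulfonyl)methyl}phenol | COc1cc(OCc2ccccc2)cc([C@@H]2COc3cc(OCc4ccccc4)ccc3C2)c1C(c1ccc(OCc2ccccc2)cc1O)S(=O)(=O)c1ccc(C)cc1
A6 | alternative 2 | 4-nitrophenyl 2-[2,3-bis(benzyloxy)-4-methoxyphenyl]acetate | COc1ccc(CC(=O)Oc2ccc([N+](=O)[O-])cc2)c(OCc2ccccc2)c1OCc1ccccc1
A7 | alternative 3 | (3R,4S)-7-(benzyloxy)-4-{4-(benzyloxy)-2-[(R)-7-(benzyloxy)chroman-3-yl]-6-methoxyphenyl}-3-[2,3-bis(benzyloxy)-4-methoxyphenyl]chroman | COc1ccc([C@@H]2COc3cc(OCc4ccccc4)ccc3[C@H]2c2c(OC)cc(OCc3ccccc3)cc2[C@@H]2COc3cc(OCc4ccccc4)ccc3C2)c(OCc2ccccc2)c1OCc1ccccc1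
A8 | alternative 3 | 3-[3-(benzyloxy)phenoxy]-1-{4-(benzyloxy)-2-[(R)-7-(benzyloxy)chroman-3-yl]-6-methoxyphenyl}-2-[2,3-bis(benzyloxy)-4-methoxyphenyl]propan-1-ol (C2 configured as C3 of the target, carbinol epimers) | COc1ccc([C@H](COc2cccc(OCc3ccccc3)c2)C(O)c2c(OC)cc(OCc3ccccc3)cc2[C@@H]2COc3cc(OCc4ccccc4)ccc3C2)c(OCc2ccccc2)c1OCc1ccccc1
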